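From the early minutes on, two of the runs point to how much carrier works.

the same everywhere: spent carrier 1.8 mol%; impurity 0.52 mM
- gamma: substrate 0.067 M; salt in the second phase 2 equiv; run made earlier
- epsilon: substrate 0.15 M; salt in the second phase 2 equiv; run made earlier
- theta: substrate 0.10 M; salt in the second phase 1 equiv; run made earlier
- flask: substrate 0.10 M; salt in the second phase 2.00 equiv; volume of the second phase over the first 0.25

| run | time / min | target / % | substrate / % |
|---|---|---|---|
| gamma | 1.33 | 51.6 | 48.1 |
| gamma | 2.50 | 69.7 | 29.2 |
| gamma | 4.00 | 82.3 | 16.8 |
| gamma | 5.00 | 86.8 | 11.7 |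
| gamma | 6.00 | 91.5 | 8.6 |
| gamma | 8.00 | 95.8 | 5.3 |
| gamma | 10.0 | 95.6 | 2.6 |
| epsilon | 0.667 | 64.8 | 37.6 |
| epsilon | 1.00 | 78.8 | 23.9 |
| epsilon | 1.50 | 84.4 | 16.1 |
| epsilon | 2.50 | 96.0 | 5.6 |
| epsilon | 4.00 | 97.7 | 2.0 |
| epsilon | 6.00 | 98.3 | 0 |
| epsilon | 10.0 | 101.1 | 0 |
| theta | 0.667 | 35.8 | 64.4 |
| theta | 1.33 | 51.8 | 48.5 |
| theta | 2.50 | 67.0 | 32.8 |
| theta | 5.00 | 78.5 | 22.1 |
| theta | 10.0 | 88.5 | 11.4 |

(each reading ± 1 percentage point)

- in the second phase: salt in the second phase, spent salt in the second phase; everything else is in the first
- charges count per volume of the first phase; a concentration in a rate is the amount of a species over the volume of its own phase; every rate counts per litre of the first phase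
- the numbers in the tables scatter with a standard deviation of 1 percentage point
- reactions considered so far: spent carrier + salt in the second phase <-> fresh carrier + spent salt in the second phase; substrate + fresh carrier -> target + spent carrier; fresh carrier + impurity -> spent catalyst
- the earlier runs hold the two phases in the same ratio of volumes as the flask asked about

1. factor on the rate of making target when 5.0% of the substrate are converted if spent carrier is charged twice over
2. factor on the rate when 5.0% of the substrate are converted if spent carrier is charged at 0.4 mol% instead

Gamma and epsilon had the same loading and the same equivalents of salt, so I compared them at equal substrate left. Epsilon held 2.70 mM of spent carrier and gamma 1.21 mM, a factor of 2.23. Yet gamma took 8.00 min to reach 5.3% of substrate, and epsilon took 2.50 min to reach 5.6%. That is a factor of 3.20 in time. The two factors did not go together.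

So I subtracted the impurity, 0.52 mM in each run, from the carrier charged. I took the impurity as the limiting reagent of that loss, since the carrier charge was larger than the impurity in both runs.

| Flask | Carrier charged | Carrier minus impurity |
|---|---|---|
| gamma | 1.21 mM | 0.686 mM |
| epsilon | 2.70 mM | 2.18 mM |
| flask | 1.80 mM | 1.28 mM |
| flask, doubled | 3.60 mM | 3.08 mM |
| flask, low loading | 0.400 mM | −0.120 mM |

I called this difference the working carrier. Its ratio between epsilon and gamma is 3.18, which matches the time factor as read. Substrate and salt differed between those runs too, with 0.15 M against 0.067 M of substrate, so I took the match as a lead, not a proof. For the doubled charge I therefore reckoned a factor of 2.41. At 0.4 mol% the charge is less than the impurity, and the subtraction gave me no usable factor, so I expected something small and named no number.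

The forecast said 2.4 and 0, with the impurity seeming to remove carrier “quickly and stoichiometrically”. The simulation gave 2.18 and 0.0660, on these steps:

    spent carrier + salt in the second phase ⇌ fresh carrier + spent salt in the second phase (K = 0.370, k = 4.70 L mol⁻¹ s⁻¹)
    substrate + fresh carrier → target + spent carrier (k = 26.0 L mol⁻¹ s⁻¹)
    fresh carrier + impurity → spent catalyst (k = 440 L mol⁻¹ s⁻¹)

The second factor is not zero, although the working carrier at that loading is −0.120 mM. That factor belongs to the moment of 5.0% conversion, which the flask as charged reached at 2.28 s. At 1.50 min the flask as charged held spent catalyst at 28.9% of the catalyst charged, with impurity at 0% of its own charge. Its working carrier is 71.1% of the carrier charged. At that time spent carrier at 46.4% and fresh carrier at 24.7% add up to 71.1%.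

All runs were generated by integration from invented constants; noise was put on by code.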